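You are asked whether the share of X among all that became X or L.J moves as you raise the charge of L from 8.00 mM to 40.0 mM. Z turns reversibly into J, and L then catches J by two steps, one giving X, the other L.J.

    Z ⇌ J (K1 = 0.26, k1 = 0.0187 s⁻¹)
    L + J → L.J (k2 = 0.352 M⁻¹ s⁻¹)
    L + J → X (k3 = 2.36 M⁻¹ s⁻¹)
    D ⇌ X, rate k4*(cs4 - [X]) while solid is left; crystals form when [X] > cs4 (cs4 = 11 mM, k4 = 1.47 s⁻¹)
    Z + E → Z.E (k5 = 2.46 M⁻¹ s⁻¹)

| setting | Thursday's | Wednesday's | Tuesday's | Monday's | Saturday's |
|---|---|---|---|---|---|
| Z | 20 mM | 20 mM | 20 mM | 20 mM | 20 mM |
| L | 8.00 mM | 10.0 mM | 15.0 mM | 25.0 mM | 40.0 mM |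
| E | 1.00 mM | 1.00 mM | 1.00 mM | 1.00 mM | 1.00 mM |
| time | 4.0 min | 4.0 min | 4.0 min | 4.0 min | 4.0 min |

* share of X in all that became X or L.J for Thursday's, Wednesday's, Tuesday's, Monday's, Saturday's, in this order
* how the row runs (hardly changes / rises, then falls / falls all the way / rises all the way / falls, then rises)

- amounts and yields of X count D too
- given per volume of solution although it is solid: D
- "hardly changes" means that all values lie within two and a half points (for a concentration: within two and a half percent of the largest)
- run time (Thursday's): 4.0 min

Turn the question round: what must the numbers say for the row to bend? With these five steps, the two steps from L + J must differ in their order in L or in J, or something must carry X or L.J out of the count. Test the first by dividing one rate by the other, and call the result the split, the selectivity factor of this pair: the rate to X over the rate to L.J.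

rate to X / rate to L.J = 2.36 M⁻¹ s⁻¹ · c_L · c_J / (0.352 M⁻¹ s⁻¹ · c_L · c_J) = 6.70

Both concentrations cancel, and time goes with them. The difference in order is nil, so these flasks get no bend from that side. My share is therefore one number, whatever c_L is:

share of X = 2.36 M⁻¹ s⁻¹ / (2.36 M⁻¹ s⁻¹ + 0.352 M⁻¹ s⁻¹) = 87.0 %

Now the second way. Crystals of D form when c_X passes 11 mM, which is 55.0 % of the Z charged. But D is counted as X, so the crystals take nothing out of the tally.

The forecast reads 87 %, 87 %, 87 %, 87 %, 87 %, and hardly changes, on the grounds that “X and L.J both form from the same pair, L + J, with the same rate order”.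

The simulation gives 87.0 %, 87.0 %, 87.0 %, 87.0 %, 87.0 %, and the row hardly changes.

In Thursday's flask the step to X uses L 6.7 times as fast as the step to L.J at 0.537 min, and 6.7 times as fast at 4.00 min, which is the split 6.70 itself. Saturday's flask, with D at 17.8 % of the Z charged, holds X at 72.9 % (D included) and L.J at 10.9 % at 4.00 min, a ratio of 6.69.

The rate constants are invented; no experiment stands behind them.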